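**Retrosynthetic overview**

1. Target 45 ⇒ methyl furanoside acid 44: one acid-triggered closure makes both oxygen bridges of the 2,7-dioxabicyclo[3.2.1]octan-3-one. Its C8–C5 bond comes from a second, acyclic Ireland–Claisen rearrangement between arm acid 28 and a glyceraldehyde-derived (Z)-allylic alcohol.
2. 28 ⇒ decalin acid 22: the axial carboxyl on the ring B quaternary carbon becomes its methyl group, and the acetal arm becomes the CH2CO2H unit that carries the bicycle.
3. Feature: in ring B the quaternary carbon C2 (methyl, bicycle) is bonded to C1, the methine with the secondary methyl, and C1 is attached to C8a of the ring A alkene C8=C8a. A carboxyl-bearing carbon bonded to an allylic carbon is the product pattern of an ester-enolate [3,3] shift, run here as a ring contraction: 22 ⇒ eight-membered lactone 19 with a (Z)-ethylidene on ring A.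
4. 19 ⇒ 4,4-dimethylcyclohex-2-enone 1: asymmetric conjugate addition of the butanoate chain with aldol trapping, dehydration, ketone reduction, E→Z olefin inversion, lactonisation and α-alkylation.
5. Ring order: ring A (from 1) → eight-membered lactone (temporary) → ring B → tetrahydrofuran ring → lactone-acetal ring.

Key step: step 10

Assumption: the (S,R,R)-phosphoramidite is taken to deliver the alkyl group to the same face of 1 as it does for cyclohex-2-enone (otherwise its enantiomer is used); decalin locants follow naphthalene numbering (C1 methine, C2 quaternary, C4a ring fusion, C8=C8a alkene).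

**Route**

Step 1
Reactants: 1 4,4-dimethylcyclohex-2-en-1-one; 2 ethyl 4-iodobutanoate; 3 acetaldehyde
Product: 6 ethyl 4-[(1R)-6-(1-hydroxyethyl)-2,2-dimethyl-5-oxocyclohexyl]butanoate (isomer mixture at C6 and the carbinol carbon), via bis(4-ethoxy-4-oxobutyl)zinc 4 (not isolated), via zinc enolate 5 (not isolated)
Conditions: 2, Et2Zn, CuI (cat.), 50 °C, then volatiles off in vacuo; 1, Cu(OTf)2 (2 mol%), (S,R,R)-phosphoramidite ligand from (S)-binaphthol and bis[(R)-1-phenylethyl]amine (4 mol%), toluene, −30 °C; then 3, −30 → 0 °C; aq. NH4Cl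
Reagents that add atoms: none
Why: Copper-catalysed enantioselective 1,4-addition of a functionalised dialkylzinc, in which the ligand sets the chain-bearing ring stereocentre, followed by aldol trapping of the zinc enolate; the two further centres are mixtures that step 2 removes.

Step 2
Reactants: 6 ethyl 4-[(1R)-6-(1-hydroxyethyl)-2,2-dimethyl-5-oxocyclohexyl]butanoate
Product: 8 ethyl 4-[(1S,6E)-6-ethylidene-2,2-dimethyl-5-oxocyclohexyl]butanoate, via mesylate 7 (not isolated)
Conditions: MsCl, Et3N, CH2Cl2, 0 °C → rt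
Reagents that add atoms: none
Why: Mesylation and E1cB elimination of the β-mesyloxy ketone should give the conjugated exocyclic enone as its thermodynamic E isomer (methyl anti to the carbonyl).

Step 3
Reactants: 8 ethyl 4-[(1S,6E)-6-ethylidene-2,2-dimethyl-5-oxocyclohexyl]butanoate
Product: 9 ethyl 4-[(1S,5R,6E)-6-ethylidene-5-hydroxy-2,2-dimethylcyclohexyl]butanoate
Conditions: (S)-2-methyl-CBS-oxazaborolidine (0.2 equiv), catecholborane, toluene, −78 °C
Reagents that add atoms: none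
Why: Corey–Bakshi–Shibata 1,2-reduction delivers hydride to the ketone face opposite the side chain, which A(1,3) strain with the E-methyl holds axial, so catalyst and substrate preference agree and the hydroxyl is set cis to the chain.

Step 4
Reactants: 9 ethyl 4-[(1S,5R,6E)-6-ethylidene-5-hydroxy-2,2-dimethylcyclohexyl]butanoate
Product: 10 ethyl 4-[8-hydroxy-2,5,5-trimethyl-1-oxaspiro[2.5]octan-4-yl]butanoate (epoxide oxygen cis to the hydroxyl)
Conditions: VO(acac)2 (cat.), t-BuOOH, CH2Cl2, 0 °C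
Reagents that add atoms: tert-butyl hydroperoxide CC(C)(C)OO
Why: Hydroxyl-directed vanadium-catalysed epoxidation of the allylic alcohol; the epoxide configuration is of no consequence because both epoxide carbons return to sp2 in step 6.

Step 5
Reactants: 10 ethyl 4-[8-hydroxy-2,5,5-trimethyl-1-oxaspiro[2.5]octan-4-yl]butanoate
Product: 11 4-[8-hydroxy-2,5,5-trimethyl-1-oxaspiro[2.5]octan-4-yl]butanoic acid
Conditions: LiOH, THF/H2O, rt; then 1 M HCl to pH 4
Reagents that add atoms: lithium hydroxide [Li+].[OH-]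
Why: Saponification frees the carboxylate so that no ester is exposed to the phosphide in step 6.

Step 6
Reactants: 11 4-[8-hydroxy-2,5,5-trimethyl-1-oxaspiro[2.5]octan-4-yl]butanoic acid
Product: 14 4-[(1S,5R,6Z)-6-ethylidene-5-hydroxy-2,2-dimethylcyclohexyl]butanoic acid, via hydroxyphosphine 12 (not isolated), via phosphonium betaine 13 (not isolated)
Conditions: LiPPh2 (0.5 M in THF, 3.5 equiv), 0 °C → rt; then MeI, rt; aq. HCl work-up
Reagents that add atoms: none
Why: Olefin inversion by the phosphorus betaine method: SN2 opening of the epoxide at the secondary carbon by Ph2P– (inversion), P-methylation and syn-elimination of the betaine convert the E- into the Z-ethylidene stereospecifically.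

Step 7
Reactants: 14 4-[(1S,5R,6Z)-6-ethylidene-5-hydroxy-2,2-dimethylcyclohexyl]butanoic acid
Product: 15 (1R,7S,11Z)-11-ethylidene-8,8-dimethyl-2-oxabicyclo[5.3.1]undecan-3-one
Conditions: 2-methyl-6-nitrobenzoic anhydride, DMAP, Et3N, toluene (high dilution, slow addition), 40 °C
Reagents that add atoms: none
Why: Shiina macrolactonisation (mixed anhydride, DMAP acyl transfer); the hydroxyl, held axial by A(1,3) strain with the Z-methyl, and the chain are cis-1,3 on the ring, which brings the reacting ends together.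

Step 8
Reactants: 16 2,2-dimethoxyethanol
Product: 17 2,2-dimethoxyethyl trifluoromethanesulfonate
Conditions: Tf2O, 2,6-lutidine, CH2Cl2, −78 °C
Reagents that add atoms: trifluoromethanesulfonic anhydride O=S(=O)(OS(=O)(=O)C(F)(F)F)C(F)(F)F
Why: O-Triflation of a primary alcohol gives an electrophile reactive enough for enolate alkylation, which the corresponding bromoacetal is not.

Step 9
Reactants: 15 (1R,7S,11Z)-11-ethylidene-8,8-dimethyl-2-oxabicyclo[5.3.1]undecan-3-one; 17 2,2-dimethoxyethyl trifluoromethanesulfonate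
Product: 19 (1R,4R,7S,11Z)-4-(2,2-dimethoxyethyl)-11-ethylidene-8,8-dimethyl-2-oxabicyclo[5.3.1]undecan-3-one (the 4S epimer forms too; both are used), via lithium enolate 18 (not isolated)
Conditions: LiN(iPr)2, THF, −78 °C; then 17, −78 → −40 °C
Reagents that add atoms: none
Why: Alkylation of the lactone lithium enolate with a primary triflate at low temperature; the new α-centre needs no control because step 10 erases it.

Step 10
Reactants: 19 (1R,4R,7S,11Z)-4-(2,2-dimethoxyethyl)-11-ethylidene-8,8-dimethyl-2-oxabicyclo[5.3.1]undecan-3-one (either C4 epimer)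
Product: 22 (1R,2R,4aS)-2-(2,2-dimethoxyethyl)-1,5,5-trimethyl-1,2,3,4,4a,5,6,7-octahydronaphthalene-2-carboxylic acid, via silyl ketene acetal 20 (not isolated), via trimethylsilyl ester 21 (not isolated)
Conditions: KN(SiMe3)2, Me3SiCl/Et3N, THF–toluene, −78 °C; then 80 °C; aq. citric acid (pH 5)
Reagents that add atoms: none
Why: Proposed new method: KN(SiMe3)2 removes the α-proton of either epimer of 19 and Me3SiCl traps the single, ring-constrained ketene acetal 20, which on warming should undergo a suprafacial [3,3] shift in which lactone C4 bonds to the ethylidene carbon, the allylic C1–O bond breaks and the alkene moves to C1=C11 inside ring A. The closest known reaction type is the Ireland–Claisen ring contraction of unsaturated lactones with nine or more ring atoms; here the lactone is eight-membered and the allyl terminus is exocyclic, so C5–C6–C7 act as a tether and ring B closes in a 6-exo sense across it. The tether allows bonding only on the alkene face that carries the lactone bridge, the six reacting atoms and the three-carbon tether forming a doubly chair-like bicyclo[3.3.1]nonane array. The secondary methyl stereocentre follows from the Z geometry of the ethylidene on that face (methyl equatorial), and the quaternary stereocentre from the bicyclic array, which puts the ketene acetal carbon (the future carboxyl) axial and the acetal arm equatorial on the new chair. The step needs the rearrangement to outrun β-elimination or ketene loss from the enolate, which immediate O-silylation at −78 °C and the short distance between C4 and the ethylidene carbon should secure.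

Step 11
Reactants: 22 (1R,2R,4aS)-2-(2,2-dimethoxyethyl)-1,5,5-trimethyl-1,2,3,4,4a,5,6,7-octahydronaphthalene-2-carboxylic acid
Product: 23 [(1R,2R,4aS)-2-(2,2-dimethoxyethyl)-1,5,5-trimethyl-1,2,3,4,4a,5,6,7-octahydronaphthalen-2-yl]methanol
Conditions: LiAlH4, THF, reflux; aq. NaOH work-up
Reagents that add atoms: none
Why: LiAlH4 reduces the hindered tertiary carboxylic acid to the neopentyl alcohol while acetal and alkene are inert.

Step 12
Reactants: 23 [(1R,2R,4aS)-2-(2,2-dimethoxyethyl)-1,5,5-trimethyl-1,2,3,4,4a,5,6,7-octahydronaphthalen-2-yl]methanol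
Product: 24 (1R,2R,4aS)-2-(2,2-dimethoxyethyl)-1,5,5-trimethyl-1,2,3,4,4a,5,6,7-octahydronaphthalene-2-carbaldehyde
Conditions: Dess–Martin periodinane, NaHCO3, CH2Cl2, rt
Reagents that add atoms: none
Why: Dess–Martin oxidation of a primary alcohol to the aldehyde under buffered conditions that spare the acetal.

Step 13
Reactants: 24 (1R,2R,4aS)-2-(2,2-dimethoxyethyl)-1,5,5-trimethyl-1,2,3,4,4a,5,6,7-octahydronaphthalene-2-carbaldehyde
Product: 26 (1S,2S,4aS)-2-(2,2-dimethoxyethyl)-1,2,5,5-tetramethyl-1,2,3,4,4a,5,6,7-octahydronaphthalene, via hydrazone 25 (not isolated)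
Conditions: N2H4·H2O, KOH, diethylene glycol, 130 °C then 200 °C
Reagents that add atoms: none
Why: Wolff–Kishner reduction (Huang–Minlon conditions) turns the hindered aldehyde into the quaternary methyl group under basic conditions in which the acetal is stable.

Step 14
Reactants: 26 (1S,2S,4aS)-2-(2,2-dimethoxyethyl)-1,2,5,5-tetramethyl-1,2,3,4,4a,5,6,7-octahydronaphthalene
Product: 28 2-[(1S,2S,4aS)-1,2,5,5-tetramethyl-1,2,3,4,4a,5,6,7-octahydronaphthalen-2-yl]acetic acid, via aldehyde 27 (not isolated)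
Conditions: 1 M HCl, THF, rt; then NaClO2, NaH2PO4, 2-methyl-2-butene, t-BuOH/H2O, 0 °C
Reagents that add atoms: water O; sodium chlorite [Na+].[O-]Cl=O
Why: Acid hydrolysis of the dimethyl acetal and Pinnick oxidation of the aldehyde give the acid for the second rearrangement, the scavenger keeping HOCl away from the ring alkene.

Step 15
Reactants: 29 (R)-2,2-dimethyl-1,3-dioxolane-4-carbaldehyde; 30 methyl (triphenylphosphoranylidene)acetate
Product: 31 methyl (2Z)-3-[(4S)-2,2-dimethyl-1,3-dioxolan-4-yl]prop-2-enoate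
Conditions: MeOH, 0 °C
Reagents that add atoms: none
Why: Wittig reaction of the stabilised ylide in methanol, which favours the Z-enoate with α-alkoxy aldehydes; the stereocentre is not touched.

Step 16
Reactants: 31 methyl (2Z)-3-[(4S)-2,2-dimethyl-1,3-dioxolan-4-yl]prop-2-enoate
Product: 32 (2Z)-3-[(4S)-2,2-dimethyl-1,3-dioxolan-4-yl]prop-2-en-1-ol
Conditions: iBu2AlH, CH2Cl2, −78 °C; Rochelle salt work-up
Reagents that add atoms: none
Why: iBu2AlH reduces the enoate to the allylic alcohol without change of alkene geometry.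

Step 17
Reactants: 28 2-[(1S,2S,4aS)-1,2,5,5-tetramethyl-1,2,3,4,4a,5,6,7-octahydronaphthalen-2-yl]acetic acid; 32 (2Z)-3-[(4S)-2,2-dimethyl-1,3-dioxolan-4-yl]prop-2-en-1-ol
Product: 33 (2Z)-3-[(4S)-2,2-dimethyl-1,3-dioxolan-4-yl]prop-2-en-1-yl 2-[(1S,2S,4aS)-1,2,5,5-tetramethyl-1,2,3,4,4a,5,6,7-octahydronaphthalen-2-yl]acetate
Conditions: DCC, DMAP (cat.), CH2Cl2, rt
Reagents that add atoms: none
Why: Steglich esterification of a primary allylic alcohol with the neopentyl-type acid.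

Step 18
Reactants: 33 (2Z)-3-[(4S)-2,2-dimethyl-1,3-dioxolan-4-yl]prop-2-en-1-yl 2-[(1S,2S,4aS)-1,2,5,5-tetramethyl-1,2,3,4,4a,5,6,7-octahydronaphthalen-2-yl]acetate
Product: 36 (2R,3R)-3-[(4S)-2,2-dimethyl-1,3-dioxolan-4-yl]-2-[(1S,2R,4aS)-1,2,5,5-tetramethyl-1,2,3,4,4a,5,6,7-octahydronaphthalen-2-yl]pent-4-enoic acid, via silyl ketene acetal 34 (not isolated), via trimethylsilyl ester 35 (not isolated)
Conditions: LiN(iPr)2, THF, −78 °C; Me3SiCl/Et3N; −78 → 60 °C; aq. NH4Cl
Reagents that add atoms: none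
Why: Ireland–Claisen rearrangement in which LiN(iPr)2 in THF gives the E-silyl ketene acetal, the chair transition state with the Z-allyl unit gives the 2,3-syn relation, and A(1,3) strain in the Z-alkene makes the new bond form anti to the dioxolane C–O bond, so that both new centres should be set as 2R,3R.

Step 19
Reactants: 36 (2R,3R)-3-[(4S)-2,2-dimethyl-1,3-dioxolan-4-yl]-2-[(1S,2R,4aS)-1,2,5,5-tetramethyl-1,2,3,4,4a,5,6,7-octahydronaphthalen-2-yl]pent-4-enoic acid
Product: 37 (3R,4R,5S)-4-ethenyl-5-(hydroxymethyl)-3-[(1S,2R,4aS)-1,2,5,5-tetramethyl-1,2,3,4,4a,5,6,7-octahydronaphthalen-2-yl]oxolan-2-one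
Conditions: AcOH/H2O (4:1), 50 °C; then PPTS (cat.), toluene, 80 °C
Reagents that add atoms: none
Why: Acidic removal of the acetonide and lactonisation of the γ-hydroxy acid, the five-membered lactone through the secondary hydroxyl being favoured over the six-membered one through the primary hydroxyl.

Step 20
Reactants: 37 (3R,4R,5S)-4-ethenyl-5-(hydroxymethyl)-3-[(1S,2R,4aS)-1,2,5,5-tetramethyl-1,2,3,4,4a,5,6,7-octahydronaphthalen-2-yl]oxolan-2-one
Product: 38 (2S,3R,4R)-3-ethenyl-5-oxo-4-[(1S,2R,4aS)-1,2,5,5-tetramethyl-1,2,3,4,4a,5,6,7-octahydronaphthalen-2-yl]oxolane-2-carboxylic acid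
Conditions: TEMPO (cat.), PhI(OAc)2, MeCN/H2O, rt
Reagents that add atoms: water O
Why: TEMPO/PhI(OAc)2 oxidation in wet acetonitrile takes the primary alcohol to the carboxylic acid and leaves lactone and alkenes alone.

Step 21
Reactants: 38 (2S,3R,4R)-3-ethenyl-5-oxo-4-[(1S,2R,4aS)-1,2,5,5-tetramethyl-1,2,3,4,4a,5,6,7-octahydronaphthalen-2-yl]oxolane-2-carboxylic acid
Product: 40 methyl (2S,3R,4R)-3-ethenyl-5-methoxy-4-[(1S,2R,4aS)-1,2,5,5-tetramethyl-1,2,3,4,4a,5,6,7-octahydronaphthalen-2-yl]oxolane-2-carboxylate (both anomers), via lactol acid 39 (not isolated)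
Conditions: iBu2AlH (3.2 equiv), CH2Cl2, −78 °C; then HCl in MeOH, rt
Reagents that add atoms: methanol CO
Why: iBu2AlH turns the acid into an aluminium carboxylate that is not reduced at −78 °C and reduces the γ-lactone to the lactol, which methanolic HCl converts into the methyl acetal while esterifying the acid (Fischer glycosidation and esterification).

Step 22
Reactants: 40 methyl (2S,3R,4R)-3-ethenyl-5-methoxy-4-[(1S,2R,4aS)-1,2,5,5-tetramethyl-1,2,3,4,4a,5,6,7-octahydronaphthalen-2-yl]oxolane-2-carboxylate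
Product: 41 methyl (2R,3R,4R)-3-ethenyl-5-methoxy-4-[(1S,2R,4aS)-1,2,5,5-tetramethyl-1,2,3,4,4a,5,6,7-octahydronaphthalen-2-yl]oxolane-2-carboxylate
Conditions: NaOMe (0.3 equiv), MeOH, 40 °C
Reagents that add atoms: none
Why: Base-mediated epimerisation α to the ester moves the methoxycarbonyl group from the all-cis arrangement to the face opposite its two ring neighbours (thermodynamic control), giving the 2R centre; no other centre is acidic.

Step 23
Reactants: 41 methyl (2R,3R,4R)-3-ethenyl-5-methoxy-4-[(1S,2R,4aS)-1,2,5,5-tetramethyl-1,2,3,4,4a,5,6,7-octahydronaphthalen-2-yl]oxolane-2-carboxylate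
Product: 43 methyl (2R,3R,4R)-3-(2-hydroxyethyl)-5-methoxy-4-[(1S,2R,4aS)-1,2,5,5-tetramethyl-1,2,3,4,4a,5,6,7-octahydronaphthalen-2-yl]oxolane-2-carboxylate, via alkylborane 42 (not isolated)
Conditions: 9-BBN, THF, rt → 50 °C; then H2O2, aq. NaOAc, 0 °C → rt
Reagents that add atoms: hydrogen peroxide OO
Why: Anti-Markovnikov hydroboration of the monosubstituted alkene with 9-BBN, which does not touch the hindered trisubstituted ring alkene, followed by buffered oxidation.

Step 24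
Reactants: 43 methyl (2R,3R,4R)-3-(2-hydroxyethyl)-5-methoxy-4-[(1S,2R,4aS)-1,2,5,5-tetramethyl-1,2,3,4,4a,5,6,7-octahydronaphthalen-2-yl]oxolane-2-carboxylate
Product: 44 2-[(2R,3R,4R)-5-methoxy-2-(methoxycarbonyl)-4-[(1S,2R,4aS)-1,2,5,5-tetramethyl-1,2,3,4,4a,5,6,7-octahydronaphthalen-2-yl]oxolan-3-yl]acetic acid
Conditions: TEMPO (cat.), PhI(OAc)2, CH2Cl2/H2O, rt
Reagents that add atoms: water O
Why: TEMPO/PhI(OAc)2 oxidation of the primary alcohol to the acid under conditions that glycosidic acetals tolerate.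

Step 25
Reactants: 44 2-[(2R,3R,4R)-5-methoxy-2-(methoxycarbonyl)-4-[(1S,2R,4aS)-1,2,5,5-tetramethyl-1,2,3,4,4a,5,6,7-octahydronaphthalen-2-yl]oxolan-3-yl]acetic acid
Product: 45 methyl (1S,5R,6R,8R)-3-oxo-8-[(1S,2R,4aS)-1,2,5,5-tetramethyl-1,2,3,4,4a,5,6,7-octahydronaphthalen-2-yl]-2,7-dioxabicyclo[3.2.1]octane-6-carboxylate
Conditions: TsOH·H2O (cat.), 4 Å molecular sieves, CH2Cl2, rt
Reagents that add atoms: none
Why: Acid-catalysed transacetalisation in which the oxocarbenium ion from the methyl acetal is captured by the carboxylic acid held on the same ring face, closing the six-membered lactone-acetal ring and fixing the acetal centre.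

**Compound list**

1 | 4,4-dimethylcyclohex-2-en-1-one | CC1(C)CCC(=O)C=C1 | starting material
2 | ethyl 4-iodobutanoate | CCOC(=O)CCCI | starting material
3 | acetaldehyde | CC=O | starting material
4 | bis(4-ethoxy-4-oxobutyl)zinc | CCOC(=O)CCC[Zn]CCCC(=O)OCC | intermediate
5 | zinc enolate of the 1,4-adduct (O–Zn–(CH2)3CO2Et) | CCOC(=O)CCC[Zn]OC1=C[C@@H](CCCC(=O)OCC)C(C)(C)CC1 | intermediate
6 | ethyl 4-[(1R)-6-(1-hydroxyethyl)-2,2-dimethyl-5-oxocyclohexyl]butanoate (isomer mixture at C6 and the carbinol carbon) | O=C1CCC(C)(C)[C@H](CCCC(=O)OCC)C1C(C)O | intermediate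
7 | ethyl 4-[(1R)-2,2-dimethyl-6-(1-methylsulfonyloxyethyl)-5-oxocyclohexyl]butanoate | O=C1CCC(C)(C)[C@H](CCCC(=O)OCC)C1C(C)OS(C)(=O)=O | intermediate
8 | ethyl 4-[(1S,6E)-6-ethylidene-2,2-dimethyl-5-oxocyclohexyl]butanoate | O=C1CCC(C)(C)[C@H](CCCC(=O)OCC)/C1=C\C | intermediate
9 | ethyl 4-[(1S,5R,6E)-6-ethylidene-5-hydroxy-2,2-dimethylcyclohexyl]butanoate | O[C@@H]1CCC(C)(C)[C@H](CCCC(=O)OCC)/C1=C\C | intermediate
10 | ethyl 4-[8-hydroxy-2,5,5-trimethyl-1-oxaspiro[2.5]octan-4-yl]butanoate (epoxide oxygen, hydroxyl and side chain on one ring face; epoxide methyl on the side of C4) | O[C@@H]1CCC(C)(C)[C@H](CCCC(=O)OCC)[C@]12O[C@H]2C | intermediate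
11 | 4-[8-hydroxy-2,5,5-trimethyl-1-oxaspiro[2.5]octan-4-yl]butanoic acid (configuration as 10) | O[C@@H]1CCC(C)(C)[C@H](CCCC(=O)O)[C@]12O[C@H]2C | intermediate
12 | 4-{6-[1-(diphenylphosphanyl)ethyl]-5,6-dihydroxy-2,2-dimethylcyclohexyl}butanoic acid (present as lithium salts; inverted at the methyl-bearing carbon) | O[C@@H]1CCC(C)(C)[C@H](CCCC(=O)O)[C@@]1(O)[C@@H](C)P(c2ccccc2)c2ccccc2 | intermediate
13 | P-methylphosphonium alkoxide (betaine) of 12 | O[C@@H]1CCC(C)(C)[C@H](CCCC(=O)O)[C@@]1([O-])[C@@H](C)[P+](C)(c2ccccc2)c2ccccc2 | intermediate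
14 | 4-[(1S,5R,6Z)-6-ethylidene-5-hydroxy-2,2-dimethylcyclohexyl]butanoic acid | O[C@@H]1CCC(C)(C)[C@H](CCCC(=O)O)/C1=C/C | intermediate
15 | (1R,7S,11Z)-11-ethylidene-8,8-dimethyl-2-oxabicyclo[5.3.1]undecan-3-one | O=C1O[C@@H]2CCC(C)(C)[C@H](CCC1)/C2=C/C | intermediate
16 | 2,2-dimethoxyethanol | COC(CO)OC | starting material
17 | 2,2-dimethoxyethyl trifluoromethanesulfonate | COC(COS(=O)(=O)C(F)(F)F)OC | intermediate
18 | lithium enolate of 15 | [Li]OC1=CCC[C@H]2C(C)(C)CC[C@@H](O1)/C2=C\C | intermediate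
19 | (1R,4R,7S,11Z)-4-(2,2-dimethoxyethyl)-11-ethylidene-8,8-dimethyl-2-oxabicyclo[5.3.1]undecan-3-one (4R drawn; the 4S epimer reacts alike) | O=C1O[C@@H]2CCC(C)(C)[C@H](CC[C@@H]1CC(OC)OC)/C2=C/C | intermediate
20 | trimethylsilyl ketene acetal of 19 | C[Si](C)(C)OC1=C(CC(OC)OC)CC[C@H]2C(C)(C)CC[C@@H](O1)/C2=C\C | intermediate
21 | trimethylsilyl ester of 22 | C[Si](C)(C)OC(=O)[C@@]1(CC(OC)OC)CC[C@@H]2C(=CCCC2(C)C)[C@H]1C | intermediate
22 | (1R,2R,4aS)-2-(2,2-dimethoxyethyl)-1,5,5-trimethyl-1,2,3,4,4a,5,6,7-octahydronaphthalene-2-carboxylic acid | OC(=O)[C@@]1(CC(OC)OC)CC[C@@H]2C(=CCCC2(C)C)[C@H]1C | intermediate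
23 | [(1R,2R,4aS)-2-(2,2-dimethoxyethyl)-1,5,5-trimethyl-1,2,3,4,4a,5,6,7-octahydronaphthalen-2-yl]methanol | OC[C@@]1(CC(OC)OC)CC[C@@H]2C(=CCCC2(C)C)[C@H]1C | intermediate
24 | (1R,2R,4aS)-2-(2,2-dimethoxyethyl)-1,5,5-trimethyl-1,2,3,4,4a,5,6,7-octahydronaphthalene-2-carbaldehyde | O=C[C@@]1(CC(OC)OC)CC[C@@H]2C(=CCCC2(C)C)[C@H]1C | intermediate
25 | hydrazone of 24 | NN=C[C@@]1(CC(OC)OC)CC[C@@H]2C(=CCCC2(C)C)[C@H]1C | intermediate
26 | (1S,2S,4aS)-2-(2,2-dimethoxyethyl)-1,2,5,5-tetramethyl-1,2,3,4,4a,5,6,7-octahydronaphthalene | C[C@@]1(CC(OC)OC)CC[C@@H]2C(=CCCC2(C)C)[C@H]1C | intermediate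
27 | 2-[(1S,2S,4aS)-1,2,5,5-tetramethyl-1,2,3,4,4a,5,6,7-octahydronaphthalen-2-yl]acetaldehyde | O=CC[C@]1(C)CC[C@@H]2C(=CCCC2(C)C)[C@H]1C | intermediate
28 | 2-[(1S,2S,4aS)-1,2,5,5-tetramethyl-1,2,3,4,4a,5,6,7-octahydronaphthalen-2-yl]acetic acid | OC(=O)C[C@]1(C)CC[C@@H]2C(=CCCC2(C)C)[C@H]1C | intermediate
29 | (R)-2,2-dimethyl-1,3-dioxolane-4-carbaldehyde | O=C[C@H]1COC(C)(C)O1 | starting material
30 | methyl (triphenylphosphoranylidene)acetate | COC(=O)C=P(c1ccccc1)(c1ccccc1)c1ccccc1 | starting material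
31 | methyl (2Z)-3-[(4S)-2,2-dimethyl-1,3-dioxolan-4-yl]prop-2-enoate | COC(=O)/C=C\[C@H]1COC(C)(C)O1 | intermediate
32 | (2Z)-3-[(4S)-2,2-dimethyl-1,3-dioxolan-4-yl]prop-2-en-1-ol | OC/C=C\[C@H]1COC(C)(C)O1 | intermediate
33 | (2Z)-3-[(4S)-2,2-dimethyl-1,3-dioxolan-4-yl]prop-2-en-1-yl 2-[(1S,2S,4aS)-1,2,5,5-tetramethyl-1,2,3,4,4a,5,6,7-octahydronaphthalen-2-yl]acetate | O=C(C[C@]1(C)CC[C@@H]2C(=CCCC2(C)C)[C@H]1C)OC/C=C\[C@H]1COC(C)(C)O1 | intermediate
34 | (E)-trimethylsilyl ketene acetal of 33 | C[Si](C)(C)O/C(OC/C=C\[C@H]1COC(C)(C)O1)=C/[C@]1(C)CC[C@@H]2C(=CCCC2(C)C)[C@H]1C | intermediate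
35 | trimethylsilyl ester of 36 | C[Si](C)(C)OC(=O)[C@H]([C@@H](C=C)[C@H]1COC(C)(C)O1)[C@]1(C)CC[C@@H]2C(=CCCC2(C)C)[C@H]1C | intermediate
36 | (2R,3R)-3-[(4S)-2,2-dimethyl-1,3-dioxolan-4-yl]-2-[(1S,2R,4aS)-1,2,5,5-tetramethyl-1,2,3,4,4a,5,6,7-octahydronaphthalen-2-yl]pent-4-enoic acid | OC(=O)[C@H]([C@@H](C=C)[C@H]1COC(C)(C)O1)[C@]1(C)CC[C@@H]2C(=CCCC2(C)C)[C@H]1C | intermediate
37 | (3R,4R,5S)-4-ethenyl-5-(hydroxymethyl)-3-[(1S,2R,4aS)-1,2,5,5-tetramethyl-1,2,3,4,4a,5,6,7-octahydronaphthalen-2-yl]oxolan-2-one | O=C1O[C@H](CO)[C@H](C=C)[C@@H]1[C@]1(C)CC[C@@H]2C(=CCCC2(C)C)[C@H]1C | intermediate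
38 | (2S,3R,4R)-3-ethenyl-5-oxo-4-[(1S,2R,4aS)-1,2,5,5-tetramethyl-1,2,3,4,4a,5,6,7-octahydronaphthalen-2-yl]oxolane-2-carboxylic acid | O=C1O[C@H](C(=O)O)[C@H](C=C)[C@@H]1[C@]1(C)CC[C@@H]2C(=CCCC2(C)C)[C@H]1C | intermediate
39 | (2S,3R,4R)-3-ethenyl-5-hydroxy-4-[(1S,2R,4aS)-1,2,5,5-tetramethyl-1,2,3,4,4a,5,6,7-octahydronaphthalen-2-yl]oxolane-2-carboxylic acid (lactol, both anomers) | OC1O[C@H](C(=O)O)[C@H](C=C)[C@@H]1[C@]1(C)CC[C@@H]2C(=CCCC2(C)C)[C@H]1C | intermediate
40 | methyl (2S,3R,4R)-3-ethenyl-5-methoxy-4-[(1S,2R,4aS)-1,2,5,5-tetramethyl-1,2,3,4,4a,5,6,7-octahydronaphthalen-2-yl]oxolane-2-carboxylate (both anomers) | COC1O[C@H](C(=O)OC)[C@H](C=C)[C@@H]1[C@]1(C)CC[C@@H]2C(=CCCC2(C)C)[C@H]1C | intermediate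
41 | methyl (2R,3R,4R)-3-ethenyl-5-methoxy-4-[(1S,2R,4aS)-1,2,5,5-tetramethyl-1,2,3,4,4a,5,6,7-octahydronaphthalen-2-yl]oxolane-2-carboxylate (both anomers) | COC1O[C@@H](C(=O)OC)[C@H](C=C)[C@@H]1[C@]1(C)CC[C@@H]2C(=CCCC2(C)C)[C@H]1C | intermediate
42 | B-alkyl-9-borabicyclo[3.3.1]nonane adduct of 41 | COC1O[C@@H](C(=O)OC)[C@H](CCB2C3CCCC2CCC3)[C@@H]1[C@]1(C)CC[C@@H]2C(=CCCC2(C)C)[C@H]1C | intermediate
43 | methyl (2R,3R,4R)-3-(2-hydroxyethyl)-5-methoxy-4-[(1S,2R,4aS)-1,2,5,5-tetramethyl-1,2,3,4,4a,5,6,7-octahydronaphthalen-2-yl]oxolane-2-carboxylate | COC1O[C@@H](C(=O)OC)[C@H](CCO)[C@@H]1[C@]1(C)CC[C@@H]2C(=CCCC2(C)C)[C@H]1C | intermediate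
44 | 2-[(2R,3R,4R)-5-methoxy-2-(methoxycarbonyl)-4-[(1S,2R,4aS)-1,2,5,5-tetramethyl-1,2,3,4,4a,5,6,7-octahydronaphthalen-2-yl]oxolan-3-yl]acetic acid | COC1O[C@@H](C(=O)OC)[C@H](CC(=O)O)[C@@H]1[C@]1(C)CC[C@@H]2C(=CCCC2(C)C)[C@H]1C | intermediate
45 | methyl (1S,5R,6R,8R)-3-oxo-8-[(1S,2R,4aS)-1,2,5,5-tetramethyl-1,2,3,4,4a,5,6,7-octahydronaphthalen-2-yl]-2,7-dioxabicyclo[3.2.1]octane-6-carboxylate | COC(=O)[C@@H]1O[C@H]2OC(=O)C[C@@H]1[C@@H]2[C@]1(C)CC[C@@H]2C(=CCCC2(C)C)[C@H]1C | target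

**Step count**

Total: 25 steps. Longest linear sequence: 22 steps (steps 1–7, 9–14, 17–25).

**Steps most likely to fail**

Step 10 (key step). The ketene acetal may not reach the bicyclic transition state, so that β-elimination of the allylic carboxylate or ketene loss takes over, or the shift may run through a boat array and lose control of the quaternary centre. The fallback uses known chemistry and sets out from 19. NaOMe in MeOH opens the lactone to methyl 2-{2-[(1S,5R,6Z)-6-ethylidene-5-hydroxy-2,2-dimethylcyclohexyl]ethyl}-4,4-dimethoxybutanoate F1. ClP(O)(OEt)2 with N-methylimidazole converts it into the allylic diethyl phosphate F2. KN(SiMe3)2 in THF (−78 → 0 °C) then closes ring B by intramolecular SN2′ alkylation of the ester enolate, a six-membered ring closure in which the tether enforces attack on the same alkene face and therefore the same secondary methyl centre. This gives methyl (1R,2R,4aS)-2-(2,2-dimethoxyethyl)-1,5,5-trimethyl-1,2,3,4,4a,5,6,7-octahydronaphthalene-2-carboxylate F3. The quaternary centre is less securely controlled here and its epimer would have to be separated. LiAlH4 reduction of F3 returns to the route at 23.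

Step 7. Intermolecular acylation (dimers and oligomers) may outrun closure of the strained eight-membered ring. The fallback closes the ring at the carbinol carbon instead and sets out from 8. Reduction with (R)-2-methyl-CBS-oxazaborolidine and catecholborane gives the C5-epimeric alcohol, ethyl 4-[(1S,5S,6E)-6-ethylidene-5-hydroxy-2,2-dimethylcyclohexyl]butanoate F4. The sequence of steps 4–6 then gives the epoxy alcohol F5, the epoxy acid F6 and 4-[(1S,5S,6Z)-6-ethylidene-5-hydroxy-2,2-dimethylcyclohexyl]butanoic acid F7. Mitsunobu lactonisation of F7 (PPh3, diisopropyl azodicarboxylate, toluene, high dilution), in which the carboxylate displaces the activated hydroxyl with inversion, returns to the route at 15.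

Step 18. Diastereoselectivity may erode because both large groups must sit axial in the chair (a boat pathway becomes competitive), or because the facial preference of the decalin opposes that of the dioxolane. The fallback takes stereocontrol from a stereogenic carbinol carbon inside the pericyclic array. From 29, Wittig reaction with Ph3P=CHC(O)CH3 gives (3E)-4-[(4S)-2,2-dimethyl-1,3-dioxolan-4-yl]but-3-en-2-one F8. Reduction with (R)-2-methyl-CBS-oxazaborolidine and BH3·SMe2 gives (2S,3E)-4-[(4S)-2,2-dimethyl-1,3-dioxolan-4-yl]but-3-en-2-ol F9. Esterification with 28 (DCC, DMAP) gives the ester F10. Enolisation with LiN(iPr)2 in THF–HMPA (Z-silyl ketene acetal) and Me3SiCl, then warming, should rearrange through a chair with all three substituents equatorial and transfer chirality from the carbinol carbon. The product is (2R,3R,4E)-3-[(4S)-2,2-dimethyl-1,3-dioxolan-4-yl]-2-[(1S,2R,4aS)-1,2,5,5-tetramethyl-1,2,3,4,4a,5,6,7-octahydronaphthalen-2-yl]hex-4-enoic acid F11. Ethenolysis of the propenyl group (second-generation Grubbs catalyst, ethylene, CH2Cl2) returns to the route at 36.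

**Further compounds**

F1 | step 10 | methyl 2-{2-[(1S,5R,6Z)-6-ethylidene-5-hydroxy-2,2-dimethylcyclohexyl]ethyl}-4,4-dimethoxybutanoate (both C2 epimers) | O[C@@H]1CCC(C)(C)[C@H](CCC(CC(OC)OC)C(=O)OC)/C1=C/C
F2 | step 10 | methyl 2-{2-[(1S,5R,6Z)-5-(diethoxyphosphoryloxy)-6-ethylidene-2,2-dimethylcyclohexyl]ethyl}-4,4-dimethoxybutanoate | CCOP(=O)(OCC)O[C@@H]1CCC(C)(C)[C@H](CCC(CC(OC)OC)C(=O)OC)/C1=C/C
F3 | step 10 | methyl (1R,2R,4aS)-2-(2,2-dimethoxyethyl)-1,5,5-trimethyl-1,2,3,4,4a,5,6,7-octahydronaphthalene-2-carboxylate | COC(=O)[C@@]1(CC(OC)OC)CC[C@@H]2C(=CCCC2(C)C)[C@H]1C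
F4 | step 7 | ethyl 4-[(1S,5S,6E)-6-ethylidene-5-hydroxy-2,2-dimethylcyclohexyl]butanoate | O[C@H]1CCC(C)(C)[C@H](CCCC(=O)OCC)/C1=C\C
F5 | step 7 | ethyl 4-[8-hydroxy-2,5,5-trimethyl-1-oxaspiro[2.5]octan-4-yl]butanoate (diastereomer of 10; epoxide oxygen cis to the hydroxyl) | O[C@H]1CCC(C)(C)[C@H](CCCC(=O)OCC)[C@@]12O[C@@H]2C
F6 | step 7 | 4-[8-hydroxy-2,5,5-trimethyl-1-oxaspiro[2.5]octan-4-yl]butanoic acid (configuration as F5) | O[C@H]1CCC(C)(C)[C@H](CCCC(=O)O)[C@@]12O[C@@H]2C
F7 | step 7 | 4-[(1S,5S,6Z)-6-ethylidene-5-hydroxy-2,2-dimethylcyclohexyl]butanoic acid | O[C@H]1CCC(C)(C)[C@H](CCCC(=O)O)/C1=C/C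
F8 | step 18 | (3E)-4-[(4S)-2,2-dimethyl-1,3-dioxolan-4-yl]but-3-en-2-one | CC(=O)/C=C/[C@H]1COC(C)(C)O1
F9 | step 18 | (2S,3E)-4-[(4S)-2,2-dimethyl-1,3-dioxolan-4-yl]but-3-en-2-ol | C[C@H](O)/C=C/[C@H]1COC(C)(C)O1
F10 | step 18 | (2S,3E)-4-[(4S)-2,2-dimethyl-1,3-dioxolan-4-yl]but-3-en-2-yl 2-[(1S,2S,4aS)-1,2,5,5-tetramethyl-1,2,3,4,4a,5,6,7-octahydronaphthalen-2-yl]acetate | O=C(C[C@]1(C)CC[C@@H]2C(=CCCC2(C)C)[C@H]1C)O[C@@H](C)/C=C/[C@H]1COC(C)(C)O1
F11 | step 18 | (2R,3R,4E)-3-[(4S)-2,2-dimethyl-1,3-dioxolan-4-yl]-2-[(1S,2R,4aS)-1,2,5,5-tetramethyl-1,2,3,4,4a,5,6,7-octahydronaphthalen-2-yl]hex-4-enoic acid | OC(=O)[C@H]([C@@H](/C=C/C)[C@H]1COC(C)(C)O1)[C@]1(C)CC[C@@H]2C(=CCCC2(C)C)[C@H]1C
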